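**Retrosynthetic overview**

Locants used below: ring C1 (C=O), C2 (bears C7, the propanoic acid stereocentre), C3 (bears the trimethylcyclohexyl ring), C4, C5, C6 (bears C16H2OCHO).
Enabling feature: the cyclohex-2-enone C1(=O)–C2=C3 with saturated C4–C5–C6 is the keto form of a 1-hydroxycyclohexa-1,3-diene. With C16 raised to an ester, C6 is a β-keto ester α-carbon, so the ring opens (retro-6π) across C5–C6 to the acyclic enol triene C6=C1(OH)–C2=C3–C4=C5, and C6 becomes a dynamic centre that a later reduction can fix.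
Disconnections (backward): CO2H and formate unmasked last; C16 ester to CH2OH after dynamic kinetic resolution at C1/C6; C5–C6 by 6π electrocyclisation; C1–C6 by malonate acylation; C3–C4 by Stille coupling of a chelation-defined (Z)-enol triflate; C2–C3 by acylation of an (R)-methylsuccinate enolate.
Ring order: the trimethylcyclohexane ring comes from 3-methylcyclohexenone (quaternary centre by asymmetric conjugate addition, gem-dimethyl from the ketone, phenyl degraded to CO2H); the cyclohexenone ring is the only ring made and is closed in the key step.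

Key step: step 11

Assumption: half-ester 7 is taken as purchased (it is the hydrogenation product of 4-methyl itaconate), and the sense of induction of the chiral catalysts in steps 1 and 12 is assigned by analogy with their usual substrates.

**Route**

Step 1
Reactants: 1 3-methylcyclohex-2-en-1-one; 2 phenylboronic acid
Product: 3 (3S)-3-methyl-3-phenylcyclohexan-1-one
Conditions: Pd(OCOCF3)2 (5 mol %), (R)-t-BuPyOX (6 mol %), NH4PF6 (30 mol %), H2O (5 equiv), ClCH2CH2Cl, 40 °C
Reagents that add atoms: none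
Why: Pd-catalysed asymmetric conjugate addition of an arylboronic acid to a β-substituted enone; the pyridine–oxazoline ligand selects the enone face and sets the quaternary centre, the (R)-ligand being chosen because it is expected to give the (S)-ketone.

Step 2
Reactants: 3 (3S)-3-methyl-3-phenylcyclohexan-1-one
Product: 4 [(1S)-1,3,3-trimethylcyclohexyl]benzene
Conditions: TiCl4 (2.2 equiv), ZnMe2 (2.2 equiv), CH2Cl2, −40 °C to 0 °C
Reagents that add atoms: dimethylzinc, C[Zn]C
Why: geminal dimethylation of a ketone by Me2TiCl2 made in the flask (methyl addition, ionisation of the tertiary titanium alkoxide, second methyl transfer); the quaternary stereocentre is not at the reacting carbon and is kept.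

Step 3
Reactants: 4 [(1S)-1,3,3-trimethylcyclohexyl]benzene
Product: 5 (1S)-1,3,3-trimethylcyclohexane-1-carboxylic acid
Conditions: RuCl3·xH2O (5 mol %), NaIO4 (15 equiv), CCl4/MeCN/H2O (2:2:3), rt
Reagents that add atoms: sodium periodate, [Na+].[O-]I(=O)(=O)=O; water, O
Why: oxidative degradation of the phenyl ring to CO2H by catalytically generated RuO4; the ipso carbon is kept and the quaternary centre bears no hydrogen that could be oxidised.

Step 4
Reactants: 5 (1S)-1,3,3-trimethylcyclohexane-1-carboxylic acid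
Product: 6 (1S)-1,3,3-trimethylcyclohexane-1-carbonyl chloride
Conditions: (COCl)2 (1.5 equiv), DMF (cat.), CH2Cl2, 0 °C to rt
Reagents that add atoms: oxalyl chloride, ClC(=O)C(=O)Cl
Why: Vilsmeier-type activation of the acid gives the acid chloride without touching the stereocentre.

Step 5
Reactants: 7 (2R)-4-methoxy-2-methyl-4-oxobutanoic acid
Product: 8 1-tert-butyl 4-methyl (2R)-2-methylbutanedioate
Conditions: tert-butyl 2,2,2-trichloroacetimidate (2 equiv), BF3·OEt2 (cat.), cyclohexane/CH2Cl2, rt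
Reagents that add atoms: tert-butyl 2,2,2-trichloroacetimidate, CC(C)(C)OC(=N)C(Cl)(Cl)Cl
Why: acid-catalysed O-tert-butylation of the free acid by the imidate; the conditions are non-basic, so the chiral-pool stereocentre C7 is kept.

Step 6
Reactants: 8 1-tert-butyl 4-methyl (2R)-2-methylbutanedioate; 6 (1S)-1,3,3-trimethylcyclohexane-1-carbonyl chloride
Product: 9 1-tert-butyl 4-methyl (2R,3RS)-2-methyl-3-[(1S)-1,3,3-trimethylcyclohexane-1-carbonyl]butanedioate
Conditions: LiN(SiMe3)2 (2.2 equiv), THF, −78 °C; then 6, −78 °C to −30 °C; aq NH4Cl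
Reagents that add atoms: none
Why: crossed Claisen C-acylation of an ester lithium enolate by an acid chloride; kinetic deprotonation should go to the unhindered CH2 next to the methyl ester rather than the tertiary CH next to the tert-butyl ester, so C7 stays (R), and the second equivalent of base stores the product as its enolate.

Step 7
Reactants: 9 1-tert-butyl 4-methyl (2R,3RS)-2-methyl-3-[(1S)-1,3,3-trimethylcyclohexane-1-carbonyl]butanedioate
Product: 10 1-tert-butyl 4-methyl (2R,3Z)-2-methyl-3-{[(1S)-1,3,3-trimethylcyclohexyl][(trifluoromethanesulfonyl)oxy]methylidene}butanedioate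
Conditions: NaH (1.05 equiv), THF, 0 °C to rt; then PhNTf2 (1.2 equiv), rt; aq NH4Cl
Reagents that add atoms: N-phenylbis(trifluoromethanesulfonimide), O=S(=O)(N(c1ccccc1)S(=O)(=O)C(F)(F)F)C(F)(F)F
Why: O-sulfonylation of a β-keto ester sodium enolate; chelation of Na between the enolate oxygen and the ester carbonyl holds them cis, which should give the (Z)-enol triflate (OTf cis to CO2Me).

Step 8
Reactants: 10 1-tert-butyl 4-methyl (2R,3Z)-2-methyl-3-{[(1S)-1,3,3-trimethylcyclohexyl][(trifluoromethanesulfonyl)oxy]methylidene}butanedioate; 11 tributyl(vinyl)stannane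
Product: 12 1-tert-butyl 4-methyl (2R,3E)-2-methyl-3-{1-[(1S)-1,3,3-trimethylcyclohexyl]prop-2-en-1-ylidene}butanedioate
Conditions: Pd(PPh3)4 (10 mol %), CuI (20 mol %), CsF (2 equiv), DMF, 45 °C
Reagents that add atoms: none
Why: Stille cross-coupling of a vinyl triflate (CuI/CsF to speed transmetalation at the hindered site) with retention of alkene geometry, so the new vinyl group C4=C5 ends cis to the C1 ester.

Step 9
Reactants: 12 1-tert-butyl 4-methyl (2R,3E)-2-methyl-3-{1-[(1S)-1,3,3-trimethylcyclohexyl]prop-2-en-1-ylidene}butanedioate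
Product: 13 (2E,3R)-4-(tert-butoxy)-3-methyl-4-oxo-2-{1-[(1S)-1,3,3-trimethylcyclohexyl]prop-2-en-1-ylidene}butanoic acid
Conditions: Me3SnOH (5 equiv), ClCH2CH2Cl, 70 °C; then 0.1 M aq HCl wash
Reagents that add atoms: trimethyltin hydroxide, C[Sn](C)(C)O
Why: mild, non-epimerising cleavage of a methyl ester by Me3SnOH; the tert-butyl ester and the allylic C7–H should be untouched.

Step 10
Reactants: 13 (2E,3R)-4-(tert-butoxy)-3-methyl-4-oxo-2-{1-[(1S)-1,3,3-trimethylcyclohexyl]prop-2-en-1-ylidene}butanoic acid; 14 magnesium bis(3-ethoxy-3-oxopropanoate)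
Product: 16 1-tert-butyl 6-ethyl (2R,3E)-2-methyl-4-oxo-3-{1-[(1S)-1,3,3-trimethylcyclohexyl]prop-2-en-1-ylidene}hexanedioate, via acyl imidazole 15 (not isolated)
Conditions: CDI (1.2 equiv), THF, rt; then 14 (1.0 equiv), THF, 40 °C; dilute aq HCl
Reagents that add atoms: 1,1'-carbonyldiimidazole, O=C(n1ccnc1)n1ccnc1
Why: Masamune–Brooks homologation, in which the acyl imidazole C-acylates the magnesium malonate chelate and decarboxylation gives the β-keto ester under near-neutral conditions that spare C7 and the diene.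

Step 11
Reactants: 16 1-tert-butyl 6-ethyl (2R,3E)-2-methyl-4-oxo-3-{1-[(1S)-1,3,3-trimethylcyclohexyl]prop-2-en-1-ylidene}hexanedioate
Product: 19 ethyl (1RS)-3-[(2R)-1-(tert-butoxy)-1-oxopropan-2-yl]-2-oxo-4-[(1S)-1,3,3-trimethylcyclohexyl]cyclohex-3-ene-1-carboxylate, via enol triene 17 (not isolated), via cyclohexadienol 18 (not isolated)
Conditions: toluene (0.02 M, degassed), BHT (cat.), 100 °C, Ar
Reagents that add atoms: none
Why: The β-keto ester enolises to the hydrogen-bonded (Z)-enol 17, a 1,3,5-hexatriene C6=C1(OH)–C2=C3–C4=C5, which should close by thermal disrotatory 6π electrocyclisation to dienol 18, and proton transfer to C4 then gives the conjugated enone 19. The closest known reaction type is the thermal 6π electrocyclisation of (Z)-configured 2-oxy-1,3,5-hexatrienes (2-silyloxy trienes, enols of dienyl 1,3-dicarbonyl compounds) to cyclohexadienes. The cyclohexenone ring closes in a six-centre pericyclic mode in which the whole triene, including the terminal CH2 (C5), ends inside the ring. The only new stereocentre, C6, is the α-carbon of a β-keto ester and is formed as an equilibrating mixture on purpose (it is fixed in step 12), so no torquoselectivity is needed, while C7 and the quaternary centre are untouched under neutral thermal conditions. The step needs C4=C5 cis to C1 across C2=C3, secured by the chelation-controlled triflate and the stereoretentive coupling, and it needs carbon closure to win over the oxa-6π closure of the dienone to a 2H-pyran, which is reversible whereas the carbon closure is not. The enol hydrogen bond holds OH and ester cis so that the inside position at C6 is H, and the crowded tetrasubstituted C2=C3 bond disfavours the s-trans conformers, which should lower the barrier.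

Step 12
Reactants: 19 ethyl (1RS)-3-[(2R)-1-(tert-butoxy)-1-oxopropan-2-yl]-2-oxo-4-[(1S)-1,3,3-trimethylcyclohexyl]cyclohex-3-ene-1-carboxylate
Product: 20 ethyl (1R,2R)-3-[(2R)-1-(tert-butoxy)-1-oxopropan-2-yl]-2-hydroxy-4-[(1S)-1,3,3-trimethylcyclohexyl]cyclohex-3-ene-1-carboxylate
Conditions: RuCl(p-cymene)[(R,R)-TsDPEN] (2 mol %), HCO2H/Et3N (5:2), CH2Cl2, 30 °C
Reagents that add atoms: none
Why: Noyori–Ikariya asymmetric transfer hydrogenation with dynamic kinetic resolution of a cyclic α-substituted β-keto ester: C6 epimerises fast through the enol, the (R,R)-catalyst is expected to give the (R)-carbinol (alkenyl C2 playing the part of the aryl group of an aryl ketone) with hydride delivered anti to the ester, so the cis hydroxy ester with the required C6 configuration should form, and the hindered tetrasubstituted C=C is not reduced.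

Step 13
Reactants: 20 ethyl (1R,2R)-3-[(2R)-1-(tert-butoxy)-1-oxopropan-2-yl]-2-hydroxy-4-[(1S)-1,3,3-trimethylcyclohexyl]cyclohex-3-ene-1-carboxylate
Product: 21 tert-butyl (2R)-2-{(5S,6R)-6-hydroxy-5-(hydroxymethyl)-2-[(1S)-1,3,3-trimethylcyclohexyl]cyclohex-1-en-1-yl}propanoate
Conditions: LiBH4 (2 equiv), MeOH (2 equiv), THF, 0 °C; aq NH4Cl
Reagents that add atoms: none
Why: chemoselective hydride reduction of the ethyl β-hydroxy ester to the primary alcohol; the tert-butyl ester is inert to LiBH4 and resists lactonisation by the neighbouring alkoxide, and C6 is no longer acidic.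

Step 14
Reactants: 21 tert-butyl (2R)-2-{(5S,6R)-6-hydroxy-5-(hydroxymethyl)-2-[(1S)-1,3,3-trimethylcyclohexyl]cyclohex-1-en-1-yl}propanoate
Product: 22 tert-butyl (2R)-2-{(5S)-5-(hydroxymethyl)-6-oxo-2-[(1S)-1,3,3-trimethylcyclohexyl]cyclohex-1-en-1-yl}propanoate
Conditions: MnO2 (activated, 20 equiv), CH2Cl2, rt
Reagents that add atoms: none
Why: selective oxidation of the secondary allylic alcohol in the presence of the primary one, which restores the C1 ketone under neutral conditions without epimerising C6.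

Step 15
Reactants: 22 tert-butyl (2R)-2-{(5S)-5-(hydroxymethyl)-6-oxo-2-[(1S)-1,3,3-trimethylcyclohexyl]cyclohex-1-en-1-yl}propanoate
Product: 23 tert-butyl (2R)-2-{(5S)-5-[(formyloxy)methyl]-6-oxo-2-[(1S)-1,3,3-trimethylcyclohexyl]cyclohex-1-en-1-yl}propanoate
Conditions: AcOCHO (preformed, 3 equiv), pyridine (3 equiv), CH2Cl2, −20 °C to 0 °C
Reagents that add atoms: acetic formic anhydride, CC(=O)OC=O
Why: O-formylation of the primary alcohol by the mixed anhydride (formyl transfer is faster than acetyl transfer); low temperature and a weak base should avoid E1cB loss of formate from the β-acyloxy ketone.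

Step 16
Reactants: 23 tert-butyl (2R)-2-{(5S)-5-[(formyloxy)methyl]-6-oxo-2-[(1S)-1,3,3-trimethylcyclohexyl]cyclohex-1-en-1-yl}propanoate
Product: 24 (2R)-2-{(5S)-5-[(formyloxy)methyl]-6-oxo-2-[(1S)-1,3,3-trimethylcyclohexyl]cyclohex-1-en-1-yl}propanoic acid
Conditions: CF3CO2H/CH2Cl2 (1:4), 0 °C; evaporation
Reagents that add atoms: none
Why: acidolysis of the tert-butyl ester (loss of isobutene) frees the acid under non-basic conditions that should leave the formate, the β-formyloxy ketone and both α-stereocentres intact.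

**Compound list**

1 | 3-methylcyclohex-2-en-1-one | CC1=CC(=O)CCC1 | starting material
2 | phenylboronic acid | OB(O)c1ccccc1 | starting material
3 | (3S)-3-methyl-3-phenylcyclohexan-1-one | c1ccccc1[C@@]1(C)CCCC(=O)C1 | intermediate
4 | [(1S)-1,3,3-trimethylcyclohexyl]benzene | c1ccccc1[C@@]1(C)CCCC(C)(C)C1 | intermediate
5 | (1S)-1,3,3-trimethylcyclohexane-1-carboxylic acid | OC(=O)[C@@]1(C)CCCC(C)(C)C1 | intermediate
6 | (1S)-1,3,3-trimethylcyclohexane-1-carbonyl chloride | ClC(=O)[C@@]1(C)CCCC(C)(C)C1 | intermediate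
7 | (2R)-4-methoxy-2-methyl-4-oxobutanoic acid | C[C@@H](C(=O)O)CC(=O)OC | starting material
8 | 1-tert-butyl 4-methyl (2R)-2-methylbutanedioate | C[C@@H](C(=O)OC(C)(C)C)CC(=O)OC | intermediate
9 | 1-tert-butyl 4-methyl (2R,3RS)-2-methyl-3-[(1S)-1,3,3-trimethylcyclohexane-1-carbonyl]butanedioate | C[C@@H](C(=O)OC(C)(C)C)C(C(=O)OC)C(=O)[C@@]1(C)CCCC(C)(C)C1 | intermediate
10 | 1-tert-butyl 4-methyl (2R,3Z)-2-methyl-3-{[(1S)-1,3,3-trimethylcyclohexyl][(trifluoromethanesulfonyl)oxy]methylidene}butanedioate | COC(=O)/C(=C(\OS(=O)(=O)C(F)(F)F)[C@@]1(C)CCCC(C)(C)C1)[C@@H](C)C(=O)OC(C)(C)C | intermediate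
11 | tributyl(vinyl)stannane | C=C[Sn](CCCC)(CCCC)CCCC | starting material
12 | 1-tert-butyl 4-methyl (2R,3E)-2-methyl-3-{1-[(1S)-1,3,3-trimethylcyclohexyl]prop-2-en-1-ylidene}butanedioate | COC(=O)/C(=C(\C=C)[C@@]1(C)CCCC(C)(C)C1)[C@@H](C)C(=O)OC(C)(C)C | intermediate
13 | (2E,3R)-4-(tert-butoxy)-3-methyl-4-oxo-2-{1-[(1S)-1,3,3-trimethylcyclohexyl]prop-2-en-1-ylidene}butanoic acid | OC(=O)/C(=C(\C=C)[C@@]1(C)CCCC(C)(C)C1)[C@@H](C)C(=O)OC(C)(C)C | intermediate
14 | magnesium bis(3-ethoxy-3-oxopropanoate) | CCOC(=O)CC(=O)[O-].CCOC(=O)CC(=O)[O-].[Mg+2] | starting material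
15 | tert-butyl (2R,3E)-3-(1H-imidazole-1-carbonyl)-2-methyl-4-[(1S)-1,3,3-trimethylcyclohexyl]hexa-3,5-dienoate | O=C(n1ccnc1)/C(=C(\C=C)[C@@]1(C)CCCC(C)(C)C1)[C@@H](C)C(=O)OC(C)(C)C | intermediate
16 | 1-tert-butyl 6-ethyl (2R,3E)-2-methyl-4-oxo-3-{1-[(1S)-1,3,3-trimethylcyclohexyl]prop-2-en-1-ylidene}hexanedioate | CCOC(=O)CC(=O)/C(=C(\C=C)[C@@]1(C)CCCC(C)(C)C1)[C@@H](C)C(=O)OC(C)(C)C | intermediate
17 | 1-tert-butyl 6-ethyl (2R,3E,4Z)-4-hydroxy-2-methyl-3-{1-[(1S)-1,3,3-trimethylcyclohexyl]prop-2-en-1-ylidene}hex-4-enedioate | CCOC(=O)/C=C(\O)/C(=C(\C=C)[C@@]1(C)CCCC(C)(C)C1)[C@@H](C)C(=O)OC(C)(C)C | intermediate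
18 | ethyl (1RS)-3-[(2R)-1-(tert-butoxy)-1-oxopropan-2-yl]-2-hydroxy-4-[(1S)-1,3,3-trimethylcyclohexyl]cyclohexa-2,4-diene-1-carboxylate | CCOC(=O)C1CC=C([C@@]2(C)CCCC(C)(C)C2)C(=C1O)[C@@H](C)C(=O)OC(C)(C)C | intermediate
19 | ethyl (1RS)-3-[(2R)-1-(tert-butoxy)-1-oxopropan-2-yl]-2-oxo-4-[(1S)-1,3,3-trimethylcyclohexyl]cyclohex-3-ene-1-carboxylate | CCOC(=O)C1CCC([C@@]2(C)CCCC(C)(C)C2)=C([C@@H](C)C(=O)OC(C)(C)C)C1=O | intermediate
20 | ethyl (1R,2R)-3-[(2R)-1-(tert-butoxy)-1-oxopropan-2-yl]-2-hydroxy-4-[(1S)-1,3,3-trimethylcyclohexyl]cyclohex-3-ene-1-carboxylate | C[C@@H](C(=O)OC(C)(C)C)C1=C([C@@]2(C)CCCC(C)(C)C2)CC[C@@H](C(=O)OCC)[C@H]1O | intermediate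
21 | tert-butyl (2R)-2-{(5S,6R)-6-hydroxy-5-(hydroxymethyl)-2-[(1S)-1,3,3-trimethylcyclohexyl]cyclohex-1-en-1-yl}propanoate | C[C@@H](C(=O)OC(C)(C)C)C1=C([C@@]2(C)CCCC(C)(C)C2)CC[C@@H](CO)[C@H]1O | intermediate
22 | tert-butyl (2R)-2-{(5S)-5-(hydroxymethyl)-6-oxo-2-[(1S)-1,3,3-trimethylcyclohexyl]cyclohex-1-en-1-yl}propanoate | C[C@@H](C(=O)OC(C)(C)C)C1=C([C@@]2(C)CCCC(C)(C)C2)CC[C@@H](CO)C1=O | intermediate
23 | tert-butyl (2R)-2-{(5S)-5-[(formyloxy)methyl]-6-oxo-2-[(1S)-1,3,3-trimethylcyclohexyl]cyclohex-1-en-1-yl}propanoate | C[C@@H](C(=O)OC(C)(C)C)C1=C([C@@]2(C)CCCC(C)(C)C2)CC[C@@H](COC=O)C1=O | intermediate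
24 | (2R)-2-{(5S)-5-[(formyloxy)methyl]-6-oxo-2-[(1S)-1,3,3-trimethylcyclohexyl]cyclohex-1-en-1-yl}propanoic acid | C[C@@H](C(=O)O)C1=C([C@@]2(C)CCCC(C)(C)C2)CC[C@@H](COC=O)C1=O | target

**Step count**

Total: 16 steps. Longest linear sequence: 15 steps (steps 1–4 and 6–16, from 1 to 24).

**Steps most likely to fail**

Step 11. The dienone may rest as its 2H-pyran valence isomer, or the diene may polymerise or be oxidised to the aromatic salicylate, faster than the carbon electrocyclisation proceeds. The fallback makes the same C5–C6 bond by enolate alkylation and sets out from 12. Hydroboration of the terminal vinyl group (9-BBN, THF; NaBO3·4H2O), followed by lactonisation onto the cis methyl ester, should give tert-butyl (2R)-2-{2-oxo-4-[(1S)-1,3,3-trimethylcyclohexyl]-5,6-dihydro-2H-pyran-3-yl}propanoate F1. LiCH2CO2Et (THF, −78 °C) should open the lactone to 1-tert-butyl 6-ethyl (2R,3E)-3-{3-hydroxy-1-[(1S)-1,3,3-trimethylcyclohexyl]propylidene}-2-methyl-4-oxohexanedioate F2. An Appel reaction (I2, PPh3, imidazole, CH2Cl2) should give 1-tert-butyl 6-ethyl (2R,3E)-3-{3-iodo-1-[(1S)-1,3,3-trimethylcyclohexyl]propylidene}-2-methyl-4-oxohexanedioate F3. K2CO3 in acetone should then close the ring by intramolecular C-alkylation of the β-keto ester (6-enolendo-exo-tet), and the route is rejoined at 19.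

Step 8. Transmetalation and reductive elimination at the tetrasubstituted triflate carbon, which sits next to a quaternary centre, may be so slow that triflate hydrolysis or protodestannylation takes over. The fallback uses a linear, less demanding alkyne partner and sets out from 10. Sonogashira coupling with ethynyltrimethylsilane (PdCl2(PPh3)2, CuI, i-Pr2NH, THF) should give 1-tert-butyl 4-methyl (2R,3Z)-2-methyl-3-{1-[(1S)-1,3,3-trimethylcyclohexyl]-3-(trimethylsilyl)prop-2-yn-1-ylidene}butanedioate F4. K2CO3 in MeOH should remove the silyl group to give 1-tert-butyl 4-methyl (2R,3Z)-2-methyl-3-{1-[(1S)-1,3,3-trimethylcyclohexyl]prop-2-yn-1-ylidene}butanedioate F5. Semihydrogenation (H2, Pd/CaCO3 poisoned with Pb(OAc)2, quinoline, EtOAc) should then give the vinyl compound, and the route is rejoined at 12.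

Step 12. The ketone is hindered and largely enolised, so hydride transfer may be slow and the discrimination between the two rapidly interconverting C6 epimers, or between the two carbonyl faces, may erode. The fallback replaces the ruthenium hydride catalyst by biocatalysis: an NADPH-dependent ketoreductase (KRED) picked from a commercial panel, with glucose and glucose dehydrogenase for cofactor recycling in pH 7 phosphate buffer with DMSO, carries out the same dynamic kinetic resolution. It sets out from 19 and comes back to the route at 20.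

Further compounds
F1 | step 11 | tert-butyl (2R)-2-{2-oxo-4-[(1S)-1,3,3-trimethylcyclohexyl]-5,6-dihydro-2H-pyran-3-yl}propanoate | C[C@@H](C(=O)OC(C)(C)C)C1=C([C@@]2(C)CCCC(C)(C)C2)CCOC1=O
F2 | step 11 | 1-tert-butyl 6-ethyl (2R,3E)-3-{3-hydroxy-1-[(1S)-1,3,3-trimethylcyclohexyl]propylidene}-2-methyl-4-oxohexanedioate | CCOC(=O)CC(=O)/C(=C(\CCO)[C@@]1(C)CCCC(C)(C)C1)[C@@H](C)C(=O)OC(C)(C)C
F3 | step 11 | 1-tert-butyl 6-ethyl (2R,3E)-3-{3-iodo-1-[(1S)-1,3,3-trimethylcyclohexyl]propylidene}-2-methyl-4-oxohexanedioate | CCOC(=O)CC(=O)/C(=C(\CCI)[C@@]1(C)CCCC(C)(C)C1)[C@@H](C)C(=O)OC(C)(C)C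
F4 | step 8 | 1-tert-butyl 4-methyl (2R,3Z)-2-methyl-3-{1-[(1S)-1,3,3-trimethylcyclohexyl]-3-(trimethylsilyl)prop-2-yn-1-ylidene}butanedioate | COC(=O)/C(=C(\C#C[Si](C)(C)C)[C@@]1(C)CCCC(C)(C)C1)[C@@H](C)C(=O)OC(C)(C)C
F5 | step 8 | 1-tert-butyl 4-methyl (2R,3Z)-2-methyl-3-{1-[(1S)-1,3,3-trimethylcyclohexyl]prop-2-yn-1-ylidene}butanedioate | COC(=O)/C(=C(\C#C)[C@@]1(C)CCCC(C)(C)C1)[C@@H](C)C(=O)OC(C)(C)C
F0 | step 12 | none | none
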